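The route rests on cutting the ring-fusion C–C bond of the cyclopentane. Without that bond the carbinol carbon C(CH3)(OH), both ring-fusion CH carbons and the CMe2 carbon of the cycloheptene, with their methyl groups, form one open dehydrolinalool-type chain. A palladium-catalysed Alder-ene cycloisomerisation of the silylated (S)-propargylic ynoate re-forms this bond, closes the five-membered ring, sets the fusion CH next to the future CMe2 carbon and leaves an exocyclic enoate plus an isopropenyl group, the two handles for building the seven-membered ring and joining the perhydrobenzoxepine half. The precursor is an acyclic 1,6-enyne: methyl ynoate, quaternary OTBS carbinol, prenyl terminus.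

Key step: step 6

Remark: lithium and magnesium salts formed by simple deprotonation (acetylides, enolates, alkoxides) are treated as the metallated form of the numbered reactant and are not numbered separately; the L-series fructose-type ketone for the Shi epoxidation is assumed to be an available catalyst.

**Left half (steps 1–8)**

Step 1
Reactants: 1 geraniol
Product: 2 (2S,3S)-2,3-epoxygeraniol
Conditions: Ti(OiPr)4 (5 mol%), L-(+)-diethyl tartrate (7.5 mol%), t-BuOOH, 4 Å MS, CH2Cl2, −20 °C
Reagents that add atoms: tert-butyl hydroperoxide, CC(C)(C)OO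
Why: Sharpless asymmetric epoxidation of the allylic alcohol, in which the L-(+)-tartrate–titanium complex should deliver oxygen to the face that gives the (2S,3S)-epoxide and so fixes the configuration of the future tertiary carbinol carbon.

Step 2
Reactants: 2 (2S,3S)-2,3-epoxygeraniol
Product: 3 (2S,3R)-3-(chloromethyl)-2-methyl-2-(4-methylpent-3-enyl)oxirane
Conditions: PPh3, CCl4, NaHCO3, reflux
Reagents that add atoms: tetrachloromethane, ClC(Cl)(Cl)Cl
Why: Appel chlorination of the primary alcohol by SN2 displacement of the oxyphosphonium ion, which leaves both epoxide carbons untouched.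

Step 3
Reactants: 3 epoxy chloride
Product: 4 (3S)-3,7-dimethyloct-6-en-1-yn-3-ol [(S)-dehydrolinalool]
Conditions: n-BuLi (3.3 equiv), THF, −40 °C to 0 °C; aq. NH4Cl
Reagents that add atoms: none
Why: Base-induced double elimination of a 2,3-epoxy chloride (deprotonation at CH2Cl opens the epoxide at the neighbouring carbon, loss of HCl from the chloroalkene gives the alkyne), in which the C–O bond at the quaternary carbon is never broken so its configuration is retained.

Step 4
Reactants: 4 (S)-dehydrolinalool
Product: 5 (3S)-3-[tert-butyl(dimethyl)silyl]oxy-3,7-dimethyloct-6-en-1-yne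
Conditions: TBSOTf, 2,6-lutidine, CH2Cl2, 0 °C to rt
Reagents that add atoms: tert-butyldimethylsilyl trifluoromethanesulfonate, CC(C)(C)[Si](C)(C)OS(=O)(=O)C(F)(F)F
Why: Silylation of the hindered tertiary propargylic alcohol with a silyl triflate and a non-nucleophilic base, giving the ether that later prevents lactonisation of the γ-oxygenated (Z)-enoate.

Step 5
Reactants: 5 silyl ether
Product: 6 methyl (4S)-4-[tert-butyl(dimethyl)silyl]oxy-4,8-dimethylnon-7-en-2-ynoate
Conditions: n-BuLi, THF, −78 °C; ClCO2Me
Reagents that add atoms: methyl chloroformate, COC(=O)Cl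
Why: Deprotonation of the terminal alkyne and C-acylation of the lithium acetylide with the chloroformate should give the ynoate without touching the silyl ether or the prenyl alkene.

Step 6
Reactants: 6 (S)-enynoate silyl ether
Product: 7 methyl (2Z)-2-[(2S,5R)-2-[tert-butyl(dimethyl)silyl]oxy-2-methyl-5-(prop-1-en-2-yl)cyclopentylidene]acetate
Conditions: Pd(OAc)2 (5 mol%), N,N'-bis(benzylidene)ethylenediamine (6 mol%), benzene, 60 °C
Reagents that add atoms: none
Why: Palladium(II) with the bis-imine ligand should bind the electron-poor alkyne and the trisubstituted alkene as a palladacyclopentene (equivalent to hydropalladation of the ynoate and carbopalladation of the alkene), take a β-hydrogen from the prenyl methyl group held cis to the metal and release the catalyst by reductive elimination, which is the known palladium-catalysed Alder-ene cycloisomerisation of 1,6-enynes to 1,4-dienes. The cyclopentane closes in a 5-exo-trig sense by bonding the internal alkyne carbon to the prenyl CH. Hydrogen and carbon add cis across the alkyne, so the enoate is (Z) with the ester on the side of the carbinol carbon. The new ring CH is controlled by the quaternary carbinol carbon across the sp2 ring carbon: in the envelope-like bicyclic transition state the C-methyl group (conformationally more demanding than OSiR3) and the incoming alkene unit should both sit pseudo-equatorial, which places isopropenyl cis to C-methyl and trans to the silyloxy group. The step needs this 1,3-diastereoselection and 1,4- over 1,3-diene formation; the first rests on the size difference between CH3 and OSi at the carbinol carbon, the second on the metallacycle holding only a methyl C–H, not the ring C–H, syn to palladium. The silyl ether is needed because the free γ-hydroxy (Z)-enoate would lactonise.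

Step 7
Reactants: 7 cyclopentylidene acetate
Product: 8 methyl 2-[(1S,2S,5S)-2-[tert-butyl(dimethyl)silyl]oxy-2-methyl-5-(prop-1-en-2-yl)cyclopentyl]acetate
Conditions: Cu(OAc)2·H2O (5 mol%), 1,2-bis(diphenylphosphino)benzene (5 mol%), (EtO)2MeSiH, t-BuOH, toluene, rt
Reagents that add atoms: none
Why: Ligated copper hydride 1,4-reduction of the β,β-disubstituted enoate, in which hydride should add to the ring carbon from the face anti to the isopropenyl and C-methyl groups (the face carrying only the silyloxy oxygen), giving CH2CO2Me cis to isopropenyl (the later cis ring fusion) and leaving the isolated 1,1-disubstituted alkene alone.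

Step 8
Reactants: 8 saturated ester
Product: 9 N-methoxy-N-methyl-2-[(1S,2S,5S)-2-[tert-butyl(dimethyl)silyl]oxy-2-methyl-5-(prop-1-en-2-yl)cyclopentyl]acetamide
Conditions: MeNH(OMe)·HCl, i-PrMgCl, THF, −20 °C to 0 °C
Reagents that add atoms: N,O-dimethylhydroxylamine hydrochloride, CNOC.Cl
Why: Direct aminolysis of the methyl ester by the magnesium amide gives the Weinreb amide without epimerisable centres being involved.

**Right half (steps 9–17)**

Step 9
Reactants: 10 (E)-geranylacetone; 11 3-[tert-butyl(dimethyl)silyl]oxypropanal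
Product: 12 (8E)-1-[tert-butyl(dimethyl)silyl]oxy-3-hydroxy-9,13-dimethyltetradeca-8,12-dien-5-one (both C-3 epimers)
Conditions: LDA, THF, −78 °C; then 11; aq. NH4Cl
Reagents that add atoms: none
Why: Kinetic deprotonation of the methyl ketone at CH3 and aldol addition to the aldehyde, the new carbinol centre being removed in the next step.

Step 10
Reactants: 12 aldol adduct
Product: 14 (3E,8E)-1-[tert-butyl(dimethyl)silyl]oxy-9,13-dimethyltetradeca-3,8,12-trien-5-one, via aldol mesylate 13 (not isolated)
Conditions: MsCl, Et3N, CH2Cl2, 0 °C to rt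
Reagents that add atoms: none
Why: Mesylation followed by E1cB elimination of the β-sulfonyloxy ketone should give the (E)-enone.

Step 11
Reactants: 14 trienone
Product: 15 (4E)-7-[tert-butyl(dimethyl)silyl]oxy-1-[(2S,3S)-3-[2-[(2S)-3,3-dimethyloxiran-2-yl]ethyl]-3-methyloxiran-2-yl]hept-4-en-3-one
Conditions: L-series fructose-derived ketone catalyst (ent-Shi ketone, 30 mol%), Oxone, K2CO3, Bu4NHSO4, MeCN/dimethoxymethane/aq. borate buffer, 0 °C
Reagents that add atoms: Oxone (potassium peroxymonosulfate), [K+].[O-]S(=O)(=O)OO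
Why: Shi asymmetric epoxidation, in which the chiral dioxirane should epoxidise both electron-rich trisubstituted alkenes through spiro transition states with the same facial sense (the (S,S) and (S) epoxides, mirror images of the (R) series from the D-fructose catalyst) and leave the electron-poor enone alkene.

Step 12
Reactants: 15 diepoxy enone
Product: 16 (Z)-triethylsilyl enol ether of 15 (OSiEt3 on C-3, C3=C4 double bond)
Conditions: Et3SiH, RhCl(PPh3)3 (2 mol%), THF, 50 °C
Reagents that add atoms: triethylsilane, CC[SiH](CC)CC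
Why: Rhodium-catalysed 1,4-hydrosilylation of the enone should give the regiodefined (Z)-silyl enol ether under neutral conditions that both epoxides tolerate.

Step 13
Reactants: 16 diepoxy silyl enol ether
Product: 18 (3S,5aS,6S,9aS)-3-hydroxy-6-(3-hydroxypropyl)-2,2,5a-trimethyloctahydro-1-benzoxepin-7(2H)-one, via silylated bicyclic ketone 17 (not isolated)
Conditions: TMSOTf, 2,6-di-tert-butyl-4-methylpyridine, CH2Cl2, −78 °C; then TBAF, THF, 0 °C to rt
Reagents that add atoms: none
Why: Lewis-acid-triggered epoxide-opening cascade in which the internal epoxide oxygen opens the silyl-activated terminal epoxide at its tertiary carbon (oxepane, retention at both CH–O carbons) and the enol ether carbon then opens the epoxonium ion at its tertiary carbon with inversion through a chair transition state, giving the trans-fused oxepane–cyclohexanone with the side chain equatorial (also the thermodynamic position at this α-carbon) before fluoride removes the TMS and TBS groups.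

Step 14
Reactants: 18 keto diol
Product: 19 (3S,5aS,6S,7R,9aS)-6-(3-hydroxypropyl)-2,2,5a,7-tetramethyldecahydro-1-benzoxepine-3,7-diol
Conditions: MeMgBr (5 equiv), CeCl3, THF, −78 °C to 0 °C
Reagents that add atoms: methylmagnesium bromide, C[Mg]Br
Why: Cerium-mediated 1,2-addition to the hindered enolisable ketone, in which the axial angular methyl group blocks axial approach so that methyl should enter equatorially and the new tertiary hydroxyl is axial, cis to the angular methyl as in the target.

Step 15
Reactants: 19 triol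
Product: 20 tris(triethylsilyl) ether of 19
Conditions: TESOTf (4 equiv), 2,6-lutidine, CH2Cl2, −78 °C to 0 °C
Reagents that add atoms: triethylsilyl trifluoromethanesulfonate, CC[Si](CC)(CC)OS(=O)(=O)C(F)(F)F
Why: Exhaustive silylation with the reactive silyl triflate should protect the primary, the secondary and the hindered tertiary hydroxyl in one operation.

Step 16
Reactants: 20 tris-TES ether
Product: 21 3-[(3S,5aS,6S,7R,9aS)-2,2,5a,7-tetramethyl-3,7-bis(triethylsilyloxy)decahydro-1-benzoxepin-6-yl]propanal
Conditions: (COCl)2, DMSO, CH2Cl2, −78 °C to −30 °C; Et3N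
Reagents that add atoms: none
Why: Swern oxidation conditions cleave a primary triethylsilyl ether and oxidise it directly to the aldehyde through the alkoxysulfonium ion, while secondary and tertiary triethylsilyl ethers are inert.

Step 17
Reactants: 21 aldehyde
Product: 22 (3S,5aS,6S,7R,9aS)-6-(but-3-yn-1-yl)-2,2,5a,7-tetramethyl-3,7-bis(triethylsilyloxy)decahydro-1-benzoxepine
Conditions: dimethyl (1-diazo-2-oxopropyl)phosphonate, K2CO3, MeOH, 0 °C to rt
Reagents that add atoms: dimethyl (1-diazo-2-oxopropyl)phosphonate, CC(=O)C(=[N+]=[N-])P(=O)(OC)OC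
Why: Seyferth–Gilbert homologation with the Ohira–Bestmann reagent should convert the aldehyde into the terminal alkyne under mild base that the silyl ethers survive.

**Union and completion (steps 18–23)**

Step 18
Reactants: 22 right-half alkyne; 9 Weinreb amide
Product: 23 ynone, 1-[(1S,2S,5S)-2-TBSO-2-methyl-5-(prop-1-en-2-yl)cyclopentyl]-6-[(3S,5aS,6S,7R,9aS)-2,2,5a,7-tetramethyl-3,7-bis(triethylsilyloxy)decahydro-1-benzoxepin-6-yl]hex-3-yn-2-one
Conditions: n-BuLi, THF, −78 °C; then 9, −78 °C to 0 °C; aq. NH4Cl
Reagents that add atoms: none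
Why: Acylation of the lithium acetylide by the Weinreb amide stops at the ketone because the chelated tetrahedral adduct persists until work-up.

Step 19
Reactants: 23 ynone
Product: 24 (2R)-propargylic alcohol of 23
Conditions: Ru[(R,R)-TsDPEN](p-cymene) (2 mol%), i-PrOH, rt
Reagents that add atoms: none
Why: Noyori asymmetric transfer hydrogenation of the alkynyl ketone, for which the (R,R)-catalyst should give the (R)-carbinol under reagent control by analogy with simple alkyl alkynyl ketones.

Step 20
Reactants: 24 propargylic alcohol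
Product: 26 (2R,3Z)-4-iodo-3-methylhex-3-en-2-ol bearing the same C-1 and C-6 substituents as 24, via alkenylmagnesium alkoxide 25 (not isolated)
Conditions: MeMgBr (5 equiv), CuI (0.2 equiv), THF, 0 °C to 40 °C; then I2, −40 °C to 0 °C
Reagents that add atoms: methylmagnesium bromide, C[Mg]Br; iodine, II
Why: Copper-catalysed anti-carbomagnesiation of the propargylic magnesium alkoxide, in which methyl adds to the alkyne carbon next to the carbinol and magnesium to the distal carbon within a five-membered chelate, and iodinolysis with retention should give the iodoalkene with iodine cis to the carbinol carbon.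

Step 21
Reactants: 26 iodoalkene
Product: 27 (1S,3aS,7R,8aS)-1-[tert-butyl(dimethyl)silyl]oxy-1,4,4,6-tetramethyl-5-[2-(bis-TES benzoxepinyl)ethyl]-1,2,3,3a,4,7,8,8a-octahydroazulen-7-ol (cis-fused)
Conditions: Pd(OAc)2 (10 mol%), PPh3 (25 mol%), HCO2Na, Et4NCl, DMF, 80 °C
Reagents that add atoms: none
Why: Reductive Heck cyclisation in which the alkenylpalladium iodide inserts the 1,1-disubstituted alkene in a 7-exo-trig mode to form the bond to the quaternary carbon, and the resulting neopentyl-type alkylpalladium, having no β-hydrogen, is reduced by formate to the second methyl of the CMe2 group, with no stereocentre being formed.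

Step 22
Reactants: 27 bicyclic allylic alcohol
Product: 30 tris-silyl ether of the target (TBS on the cyclopentanol oxygen, TES on both benzoxepine oxygens), via allylic sulfonylhydrazide 28 (not isolated), via allylic diazene 29 (not isolated)
Conditions: PPh3, DEAD, 2-nitrobenzenesulfonylhydrazide, N-methylmorpholine, −30 °C to 23 °C
Reagents that add atoms: none
Why: Mitsunobu displacement by the sulfonylhydrazide inverts the carbinol carbon, loss of sulfinate gives the allylic diazene on the face of the ring-fusion hydrogens, and its retro-ene loss of N2 should deliver hydrogen suprafacially to the tetrasubstituted alkene carbon on that face while the double bond moves to CH=C(CH3) (reductive 1,3-transposition), which sets the last stereocentre and the alkene position together.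

Step 23
Reactants: 30 tris-silyl ether
Product: 31 target CNP0183476.2
Conditions: TBAF (excess), THF, 60 °C
Reagents that add atoms: none
Why: Fluoride-mediated desilylation should cleave the two triethylsilyl ethers and, on heating, the tertiary TBS ether, while the trisubstituted alkene, the oxepane and the tertiary alcohols are inert to fluoride.

**Compound list**

1 | geraniol | OC/C=C(\C)CCC=C(C)C | starting material
2 | (2S,3S)-2,3-epoxygeraniol | CC(C)=CCC[C@]1(C)O[C@H]1CO | intermediate
3 | (2S,3R)-3-(chloromethyl)-2-methyl-2-(4-methylpent-3-enyl)oxirane | CC(C)=CCC[C@]1(C)O[C@H]1CCl | intermediate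
4 | (3S)-3,7-dimethyloct-6-en-1-yn-3-ol | C#C[C@@](C)(O)CCC=C(C)C | intermediate
5 | (3S)-3-[tert-butyl(dimethyl)silyl]oxy-3,7-dimethyloct-6-en-1-yne | C#C[C@@](C)(O[Si](C)(C)C(C)(C)C)CCC=C(C)C | intermediate
6 | methyl (4S)-4-[tert-butyl(dimethyl)silyl]oxy-4,8-dimethylnon-7-en-2-ynoate | COC(=O)C#C[C@@](C)(O[Si](C)(C)C(C)(C)C)CCC=C(C)C | intermediate
7 | methyl (2Z)-2-[(2S,5R)-2-[tert-butyl(dimethyl)silyl]oxy-2-methyl-5-(prop-1-en-2-yl)cyclopentylidene]acetate | COC(=O)/C=C1/[C@H](CC[C@]1(C)O[Si](C)(C)C(C)(C)C)C(C)=C | intermediate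
8 | methyl 2-[(1S,2S,5S)-2-[tert-butyl(dimethyl)silyl]oxy-2-methyl-5-(prop-1-en-2-yl)cyclopentyl]acetate | COC(=O)C[C@H]1[C@H](CC[C@]1(C)O[Si](C)(C)C(C)(C)C)C(C)=C | intermediate
9 | Weinreb amide of 8 | CON(C)C(=O)C[C@H]1[C@H](CC[C@]1(C)O[Si](C)(C)C(C)(C)C)C(C)=C | intermediate
10 | (5E)-6,10-dimethylundeca-5,9-dien-2-one | CC(C)=CCC/C(C)=C/CCC(C)=O | starting material
11 | 3-[tert-butyl(dimethyl)silyl]oxypropanal | O=CCCO[Si](C)(C)C(C)(C)C | starting material
12 | aldol adduct (C-3 epimers) | CC(C)=CCC/C(C)=C/CCC(=O)CC(O)CCO[Si](C)(C)C(C)(C)C | intermediate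
13 | mesylate of 12 | CC(C)=CCC/C(C)=C/CCC(=O)CC(CCO[Si](C)(C)C(C)(C)C)OS(C)(=O)=O | intermediate
14 | (3E,8E)-trienone | CC(C)=CCC/C(C)=C/CCC(=O)/C=C/CCO[Si](C)(C)C(C)(C)C | intermediate
15 | (S,S,S)-diepoxy enone | CC1(C)O[C@H]1CC[C@]2(C)O[C@H]2CCC(=O)/C=C/CCO[Si](C)(C)C(C)(C)C | intermediate
16 | (Z)-triethylsilyl enol ether | CC1(C)O[C@H]1CC[C@]2(C)O[C@H]2CC/C(O[Si](CC)(CC)CC)=C/CCCO[Si](C)(C)C(C)(C)C | intermediate
17 | bicyclic ketone with 3-OTMS and primary OTBS | CC(C)(C)[Si](C)(C)OCCC[C@H]1[C@]2(C)CC[C@H](O[Si](C)(C)C)C(C)(C)O[C@H]2CCC1=O | intermediate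
18 | bicyclic keto diol | OCCC[C@H]1[C@]2(C)CC[C@H](O)C(C)(C)O[C@H]2CCC1=O | intermediate
19 | bicyclic triol | OCCC[C@H]1[C@]2(C)CC[C@H](O)C(C)(C)O[C@H]2CC[C@@]1(C)O | intermediate
20 | tris(triethylsilyl) ether of 19 | CC[Si](CC)(CC)OCCC[C@H]1[C@]2(C)CC[C@H](O[Si](CC)(CC)CC)C(C)(C)O[C@H]2CC[C@@]1(C)O[Si](CC)(CC)CC | intermediate
21 | right-half aldehyde | O=CCC[C@H]1[C@]2(C)CC[C@H](O[Si](CC)(CC)CC)C(C)(C)O[C@H]2CC[C@@]1(C)O[Si](CC)(CC)CC | intermediate
22 | right-half alkyne | C#CCC[C@H]1[C@]2(C)CC[C@H](O[Si](CC)(CC)CC)C(C)(C)O[C@H]2CC[C@@]1(C)O[Si](CC)(CC)CC | intermediate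
23 | ynone | O=C(C[C@H]1[C@H](CC[C@]1(C)O[Si](C)(C)C(C)(C)C)C(C)=C)C#CCC[C@H]2[C@]3(C)CC[C@H](O[Si](CC)(CC)CC)C(C)(C)O[C@H]3CC[C@@]2(C)O[Si](CC)(CC)CC | intermediate
24 | (2R)-propargylic alcohol | O[C@H](C[C@H]1[C@H](CC[C@]1(C)O[Si](C)(C)C(C)(C)C)C(C)=C)C#CCC[C@H]2[C@]3(C)CC[C@H](O[Si](CC)(CC)CC)C(C)(C)O[C@H]3CC[C@@]2(C)O[Si](CC)(CC)CC | intermediate
25 | alkenylmagnesium bromide, bromomagnesium alkoxide | Br[Mg]O[C@H](C[C@H]1[C@H](CC[C@]1(C)O[Si](C)(C)C(C)(C)C)C(C)=C)/C(C)=C(\[Mg]Br)CC[C@H]2[C@]3(C)CC[C@H](O[Si](CC)(CC)CC)C(C)(C)O[C@H]3CC[C@@]2(C)O[Si](CC)(CC)CC | intermediate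
26 | (2R,3Z)-iodoalkenyl carbinol | O[C@H](C[C@H]1[C@H](CC[C@]1(C)O[Si](C)(C)C(C)(C)C)C(C)=C)/C(C)=C(\I)CC[C@H]2[C@]3(C)CC[C@H](O[Si](CC)(CC)CC)C(C)(C)O[C@H]3CC[C@@]2(C)O[Si](CC)(CC)CC | intermediate
27 | cis-fused (7R)-octahydroazulen-7-ol | O[C@@H]1C[C@H]2[C@H](CC[C@]2(C)O[Si](C)(C)C(C)(C)C)C(C)(C)C(CC[C@H]3[C@]4(C)CC[C@H](O[Si](CC)(CC)CC)C(C)(C)O[C@H]4CC[C@@]3(C)O[Si](CC)(CC)CC)=C1C | intermediate
28 | N-allylic N-(2-nitrobenzenesulfonyl)hydrazine, inverted at C-7 | NN([C@H]1C[C@H]2[C@H](CC[C@]2(C)O[Si](C)(C)C(C)(C)C)C(C)(C)C(CC[C@H]3[C@]4(C)CC[C@H](O[Si](CC)(CC)CC)C(C)(C)O[C@H]4CC[C@@]3(C)O[Si](CC)(CC)CC)=C1C)S(=O)(=O)c1ccccc1[N+](=O)[O-] | intermediate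
29 | allylic monoalkyl diazene | N=N[C@H]1C[C@H]2[C@H](CC[C@]2(C)O[Si](C)(C)C(C)(C)C)C(C)(C)C(CC[C@H]3[C@]4(C)CC[C@H](O[Si](CC)(CC)CC)C(C)(C)O[C@H]4CC[C@@]3(C)O[Si](CC)(CC)CC)=C1C | intermediate
30 | tris-silyl ether of the target | CC1=CC[C@H]2[C@H](CC[C@]2(C)O[Si](C)(C)C(C)(C)C)C(C)(C)[C@@H]1CC[C@H]1[C@]2(C)CC[C@H](O[Si](CC)(CC)CC)C(C)(C)O[C@H]2CC[C@@]1(C)O[Si](CC)(CC)CC | intermediate
31 | (1S,3aS,5R,8aS)-5-[2-[(3S,5aS,6S,7R,9aS)-3,7-dihydroxy-2,2,5a,7-tetramethyldecahydro-1-benzoxepin-6-yl]ethyl]-1,4,4,6-tetramethyl-1,2,3,3a,4,5,8,8a-octahydroazulen-1-ol | CC1=CC[C@H]2[C@H](CC[C@]2(C)O)C(C)(C)[C@@H]1CC[C@H]1[C@]2(C)CC[C@H](O)C(C)(C)O[C@H]2CC[C@@]1(C)O | target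

Total step count: 23.
Longest linear sequence: 15 steps (steps 9–17, then 18–23).

**Steps most likely to fail**

Step 6. The cyclisation may proceed with insufficient 1,3-diastereoselection between the quaternary carbinol carbon and the new ring CH, may be slow at the hindered propargylic centre, or may eliminate toward the ring C–H to give the conjugated diene. The fallback sets out from 6 and returns at 8. Conjugate hydroiodination of the ynoate (NaI, AcOH, 70 °C) should give methyl (2Z,4S)-4-[tert-butyl(dimethyl)silyl]oxy-3-iodo-4,8-dimethylnona-2,7-dienoate F1. A 5-exo intramolecular Heck reaction onto the prenyl alkene (Pd(OAc)2, PPh3, Ag2CO3, MeCN, 80 °C), with β-hydride elimination from a methyl group, should then give the (2E) geometric isomer of 7, F2. Its copper hydride reduction under the conditions of step 7 leads to 8, since the alkene geometry is lost there.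

Step 21. Formate may reduce the alkenylpalladium before the slow 7-exo insertion into the hindered 1,1-disubstituted alkene (net hydrodeiodination), or insertion may occur in the 8-endo sense. The fallback sets out from 26 and returns at 27. It reverses the order of events: iron-hydride hydrogen-atom transfer to the isopropenyl group (Fe(acac)3, PhSiH3) forms the tertiary radical first, and a nickel catalyst (NiBr2·diglyme, 4,4'-di-tert-butylbipyridine) captures it and couples it with the alkenyl iodide. This is a Markovnikov-selective metal-hydride/nickel dual-catalytic coupling, so the quaternary carbon no longer depends on migratory insertion; no further compound is needed (F0).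

Step 20. Carbomagnesiation of the internal alkyne of a hindered secondary propargylic alkoxide may be sluggish, may lose regiocontrol, or the alkenylmagnesium may be protonated before iodination. The fallback sets out from 23 and returns at 27, and brings the methyl group in after ring closure:
- Hydroiodination of the ynone (NaI, AcOH, MeCN, rt) should give the (Z)-β-iodo enone F3.
- Reductive Heck closure as in step 21 should give the bicyclic enone F4.
- α-Iodination (I2, pyridine, CH2Cl2) should give the α-iodo enone F5.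
- Stille methylation (Me4Sn, Pd(PPh3)4, CuI, NMP) should give the α-methyl enone F6.
- Corey–Bakshi–Shibata reduction ((S)-methyl oxazaborolidine, catecholborane, toluene, −78 °C) should give the (7R)-allylic alcohol 27 under reagent control.

Further compounds
F1 | step 6 | methyl (2Z,4S)-4-[tert-butyl(dimethyl)silyl]oxy-3-iodo-4,8-dimethylnona-2,7-dienoate | COC(=O)/C=C(\I)[C@@](C)(O[Si](C)(C)C(C)(C)C)CCC=C(C)C
F2 | step 6 | methyl (2E)-2-[(2S,5R)-2-[tert-butyl(dimethyl)silyl]oxy-2-methyl-5-(prop-1-en-2-yl)cyclopentylidene]acetate | COC(=O)/C=C1\[C@H](CC[C@]1(C)O[Si](C)(C)C(C)(C)C)C(C)=C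
F3 | step 20 | (3Z)-4-iodohex-3-en-2-one bearing the C-1 and C-6 substituents of 23 | O=C(C[C@H]1[C@H](CC[C@]1(C)O[Si](C)(C)C(C)(C)C)C(C)=C)/C=C(\I)CC[C@H]2[C@]3(C)CC[C@H](O[Si](CC)(CC)CC)C(C)(C)O[C@H]3CC[C@@]2(C)O[Si](CC)(CC)CC
F4 | step 20 | cis-fused hexahydroazulen-7-one with C5=C6 double bond and H at C-6 | O=C1C[C@H]2[C@H](CC[C@]2(C)O[Si](C)(C)C(C)(C)C)C(C)(C)C(CC[C@H]3[C@]4(C)CC[C@H](O[Si](CC)(CC)CC)C(C)(C)O[C@H]4CC[C@@]3(C)O[Si](CC)(CC)CC)=C1
F5 | step 20 | 6-iodo derivative of F4 | O=C1C[C@H]2[C@H](CC[C@]2(C)O[Si](C)(C)C(C)(C)C)C(C)(C)C(CC[C@H]3[C@]4(C)CC[C@H](O[Si](CC)(CC)CC)C(C)(C)O[C@H]4CC[C@@]3(C)O[Si](CC)(CC)CC)=C1I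
F6 | step 20 | 6-methyl derivative of F4 | O=C1C[C@H]2[C@H](CC[C@]2(C)O[Si](C)(C)C(C)(C)C)C(C)(C)C(CC[C@H]3[C@]4(C)CC[C@H](O[Si](CC)(CC)CC)C(C)(C)O[C@H]4CC[C@@]3(C)O[Si](CC)(CC)CC)=C1C
F0 | step 21 | none | none
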